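## Structural features

The target is a flavone: a 4H-chromen-4-one (benzo ring A fused to pyranone ring C) that carries aryl ring B on C2 through the C2–C1' bond. Ring A is fully substituted, with oxygen on every carbon in the alternating order 5-OH, 6-OMe, 7-OH, 8-OMe, and ring C has a methoxy group on C3 next to the C4 carbonyl. Ring B is a 2',5'-dihydroxy-4'-methoxyphenyl group, that is, a methoxyhydroquinone. There is no stereocentre, so every selectivity question is one of regio- or chemoselectivity. Three elements are fragile: the hydroquinone ring B (air oxidation to a quinone, above all in base), C2 of the chromone (conjugate attack by hard nucleophiles opens ring C), and the 2'-oxygen, which can close a furan ring onto any leaving group at C3. The real difficulty is ring A: five contiguous oxygens must be told apart as hydroxyl or methoxyl, and ring C must be closed onto this crowded ring without a regiochemical choice. The key step exploits the fact that C2 and C3 can be the two carbons of an alkyne between the C4 carbonyl and C1' of ring B. The ring-A aryl ketone then has two equivalent ortho oxygens (the future O1 and 5-O), so either may attack C2 and only one chromone can result, while C3 receives the iodine that later becomes the 3-methoxy group.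

## Logic of the disconnections

21 to 20: the four O–benzyl bonds at 5-O, 7-O, 2'-O and 5'-O are cut. The free phenols, and the oxidisable hydroquinone of ring B in particular, then appear only in the last operation. Benzyl is the one group that should survive every earlier condition (K2CO3, NaOMe, CuI, PdCl2(PPh3)2, 16) and leave in a single neutral step. The forward step must spare the C2=C3 bond and the four methyl ethers.

20 to 18 and 19: the C3–OMe bond is cut back to C3–I. The 3-oxygen then need not be carried through the assembly, because the ring closure places the halogen at C3 at no cost. The forward step is a CuI-mediated C–O coupling in a basic medium, and no phenoxide may be present in it. A free 2'-oxygen would close a five-membered ring onto C3 (a benzofuran-fused chromone) in preference to the intermolecular coupling with 19. Ring B is therefore carried as benzyl ethers and not as esters, which this medium would cleave. Esters would also be at risk under the amine, CuI and acetylide conditions earlier in the route.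

18 to 15 and 16 (through 17): the O1–C2 bond is cut, together with C3–I. Ring C opens to an aryl alkynyl ketone whose ring A bears two equivalent ortho benzyloxy groups. The gain is a linear precursor from which ring C and its C3 handle arise in one step. The forward step demands attack of a ring-A oxygen on the alkyne carbon joined to ring B, not attack of the 2'-oxygen on the other alkyne carbon, and no iodination of ring B.

15 to 14: no skeletal bond is cut; the C4 ketone is taken back to a carbinol. The ynone can then be assembled from an aldehyde without an acid chloride and without a separate alkyne protecting group. The forward oxidation must be neutral, since 14 ionises easily.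

14 to 9 and 13: the C2–C1' bond (alkyne carbon to ring B) is cut. This joins two aromatic halves of similar size at a late, convergent point. The forward coupling must run under mild basic conditions that leave the acid-labile carbinol of 9 alone.

9 to 7 and 8: the C3–C4 bond is cut, so that C2 and C3 arrive as a two-carbon nucleophile on the ring-A aldehyde. The demand is 1,2-addition to an aldehyde flanked by two benzyloxy groups.

7 to 5 and 6, then 5 to 3 and 4: the C6–O and C8–O bonds are cut back to C–Br and then to C–H. The two free ring positions of 3 are exactly C6 and C8 of the target, and the formyl group occupies the third, so bromination is exhaustive and needs no stoichiometric control. The distinction between methoxyl (6, 8) and future hydroxyl (5, 7, O1) is written into the order of events. The forward methoxylation must work at bromides flanked by two benzyloxy groups and must tolerate the aldehyde.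

3 to 1 and 2: three O–benzyl bonds are cut. The starting ring already holds the C4 carbon and the 1,3,5-oxygen pattern. The forward step demands O- over C-alkylation.

13 to 11 and 12, then 11 to 10 and 2: the C1'–I bond and two O–benzyl bonds are cut. Iodination para to the methoxy group of 11 gives the ring-B pattern directly, and 10 already holds all three oxygens.

## Other disconnections considered

Alternative 1: The cut is O1–C8a. Forward, the triacetylated 2-methoxy-1,3-diketone A1 (syringyl ketone on one side, ring-B ketone on the other) would be oxidised at an anode. The enol oxygen next to ring B should attack an ortho carbon of the syringyl ring and, after loss of two electrons and two protons, give chromone A2.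
- In favour: the syringyl ring is symmetrical, so both ortho carbons lead to the same product. The 3-methoxy group is already in A1, so no halide and no CuI-mediated step are needed at C3; on this point it is better than the chosen plan. A1 should be reachable in few steps by Claisen-type acylation, and the oxidant is an electrode, so up to the ring closure it is also better on step count and reagent economy.
- Against: A2 does not have the oxygen pattern of 21. A syringyl ring supplies only the oxygens of C6, C7 and C8, so C5 of A2 is a C–H and the 5-hydroxyl is missing. A further peri C5–H hydroxylation, directed by the C4 carbonyl and flanked by the 6-methoxy group, would have to follow, on an electron-rich flavone that is easily over-oxidised.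
- The key step itself is a dehydrogenative C–O coupling onto an arene made less nucleophilic by its acetoxy group. The enol and ring B are oxidisable too, and the other enol oxygen could close onto C6' of ring B to give the chromone with the two rings exchanged.
- Comparison: the chosen plan has all five ring-A oxygens in place before closure and forms O1–C2 by a polar cyclisation with close precedent. Alternative 1 is shorter on paper but needs two uncertain oxidations where the chosen plan needs none.

Alternative 2: The cuts are C7–C8 and C4a–C5; ring A is made last on a ring C derived from kojic acid A3. Forward, the 2-aryl-3-methoxy-6-(methoxymethyl)pyran-4-one A4 would be deprotonated at the methoxymethyl carbon. The extended enolate should be acylated there by dimethyl methoxymalonate A5 (C7–C8). The keto ester should then close by attack of the pyranone carbon that becomes C4a on the second ester (C4a–C5) and tautomerise to the resorcinol ring of A6.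
- In favour: the ring-A pattern is fixed by the two building blocks with no ambiguity. The 5,7-diol emerges free, so ring A needs no protecting groups, no bromination and no CuI-mediated methoxylation, and the 3-methoxy group comes from the enolic hydroxyl of A3. On protecting-group economy and step count (about eight operations against eleven) it is better than the chosen plan.
- Against: A5 is a far stronger C–H acid than the methoxymethyl group of A4, so proton transfer to the dienolate should compete with acylation. The carbanion sits on an oxygen-bearing carbon and is not well stabilised. The pyranone is itself open to conjugate attack and ring opening by strong bases. The Claisen closure asks the weakly nucleophilic vinylogous-ester carbon to attack an ester, which probably needs a second deprotonation.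
- Comparison: the chosen plan builds on intact aromatic rings and each of its steps has a close analogue. Alternative 2 is the more economical design, but its single key operation must succeed in three respects at once (site of deprotonation, C-acylation, ring closure).

Alternative 3: The cuts are C3–C4 and O1–C2. Forward, the lithium enolate of the ω-methoxyacetophenone A8 would attack the lactone-type carbonyl of the benzodioxinone A7. The ketal fragment is lost, the ring-A phenoxide is set free, and on acidification the phenol condenses on the aryl ketone to close ring C and give A9.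
- In favour: A9 is the same compound as 20, so the end-game is identical (equal). The 3-methoxy group arrives with A8, so neither the iodide nor the CuI-mediated etherification at C3 is needed; on this point it is better than the chosen plan. Acylation followed by cyclodehydration is the classical flavone construction and is at least the equal of the iodocyclisation in mechanistic security.
- Against: ring A must be desymmetrised as a salicylate, with one ortho oxygen in the ketal and the other as a benzyl ether. The methoxide-based introduction of the 6- and 8-methoxy groups would open the dioxinone, so the heterocycle has to be made afterwards from a mono-phenol acid, which needs an extra oxidation, a selective mono-debenzylation and a ketalisation beyond 7.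
- The carbonyl of A7 is flanked by the 5-benzyloxy group. The β-diketone formed is more acidic than A8 and consumes a second equivalent of enolate. The acid closure must be mild enough for four benzyl ethers.
- Comparison: the chosen plan keeps ring A symmetrical until the very step that closes ring C, and so avoids the desymmetrisation altogether. Step counts are about equal. Alternative 3 is safer at C3 and less safe in the preparation of its ring-A component.

Key step: step 9

Remark: ring B is carried as benzyl ethers throughout, because acetates would not survive the basic C3 methoxylation and would release the 2'-phenoxide next to the C3 iodide. Carbinols 9 and 14 are racemic; their single stereocentre is removed in step 8 and the target is achiral.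

## Route

Step 1
Reactants: 1 2,4,6-trihydroxybenzaldehyde; 2 benzyl bromide
Product: 3 2,4,6-tris(benzyloxy)benzaldehyde
Conditions: BnBr (3.6 equiv), K2CO3, DMF, N2, 70 °C
Reagents that add atoms: benzyl bromide, BrCc1ccccc1
Why: Williamson O-alkylation of the three phenoxides. The formyl group lowers the carbon nucleophilicity of the ring, and a polar aprotic solvent with a potassium counter-ion favours O- over C-benzylation; excess reagent and warming should bring the two hydrogen-bonded ortho hydroxyls to completion.

Step 2
Reactants: 3 2,4,6-tris(benzyloxy)benzaldehyde; 4 N-bromosuccinimide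
Product: 5 2,4,6-tris(benzyloxy)-3,5-dibromobenzaldehyde
Conditions: NBS (2.1 equiv), MeCN, 0 °C to rt, dark
Reagents that add atoms: N-bromosuccinimide, O=C1CCC(=O)N1Br
Why: Electrophilic aromatic bromination. C3 and C5 are the only free positions, each ortho or para to all three benzyloxy groups and meta to the aldehyde, so dibromination should be exhaustive and unambiguous.

Step 3
Reactants: 5 2,4,6-tris(benzyloxy)-3,5-dibromobenzaldehyde; 6 sodium methoxide
Product: 7 2,4,6-tris(benzyloxy)-3,5-dimethoxybenzaldehyde
Conditions: NaOMe (6 equiv), CuI (20 mol%), MeOH–DMF, 100 °C
Reagents that add atoms: sodium methoxide, [Na+].[O-]C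
Why: CuI-catalysed Ullmann-type methoxylation of aryl bromides, a reaction practised on bromobenzaldehydes of the vanillin series. The aldehyde has no α-hydrogen and is shielded by two ortho benzyloxy groups.

Step 4
Reactants: 7 2,4,6-tris(benzyloxy)-3,5-dimethoxybenzaldehyde; 8 ethynylmagnesium bromide
Product: 9 (±)-1-[2,4,6-tris(benzyloxy)-3,5-dimethoxyphenyl]prop-2-yn-1-ol
Conditions: HC≡CMgBr (0.5 M in THF, 1.5 equiv), THF, 0 °C to rt; aq. NH4Cl
Reagents that add atoms: ethynylmagnesium bromide, C#C[Mg]Br
Why: Grignard 1,2-addition of an acetylide to an aromatic aldehyde; the carbinol forms as a racemate and its stereocentre is removed in step 8. The electron-rich benzylic carbinol ionises easily, so it should be passed only through triethylamine-washed silica and used without delay.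

Step 5
Reactants: 10 methoxyhydroquinone (2-methoxybenzene-1,4-diol); 2 benzyl bromide
Product: 11 1,4-bis(benzyloxy)-2-methoxybenzene
Conditions: BnBr (2.4 equiv), K2CO3, degassed DMF, N2, rt to 50 °C
Reagents that add atoms: benzyl bromide, BrCc1ccccc1
Why: Williamson ether synthesis on both phenols. Exclusion of air keeps the hydroquinone anion from oxidising to the quinone before it is alkylated.

Step 6
Reactants: 11 1,4-bis(benzyloxy)-2-methoxybenzene; 12 N-iodosuccinimide
Product: 13 1,4-bis(benzyloxy)-2-iodo-5-methoxybenzene
Conditions: NIS (1.05 equiv), TFA (10 mol%), MeCN, 0 °C to rt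
Reagents that add atoms: N-iodosuccinimide, O=C1CCC(=O)N1I
Why: Electrophilic aromatic iodination. The position para to the methoxy group and ortho to a benzyloxy group is the usual site of substitution in 1,2,4-trialkoxybenzenes; the position between two oxygens is hindered and the third has only one ortho donor.

Step 7
Reactants: 9 (±)-1-[2,4,6-tris(benzyloxy)-3,5-dimethoxyphenyl]prop-2-yn-1-ol; 13 1,4-bis(benzyloxy)-2-iodo-5-methoxybenzene
Product: 14 (±)-3-[2,5-bis(benzyloxy)-4-methoxyphenyl]-1-[2,4,6-tris(benzyloxy)-3,5-dimethoxyphenyl]prop-2-yn-1-ol
Conditions: PdCl2(PPh3)2 (3 mol%), CuI (5 mol%), Et3N–THF, degassed, rt to 45 °C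
Reagents that add atoms: none
Why: Sonogashira coupling of a terminal alkyne with an aryl iodide, which joins C2 to C1'. The basic, mild medium leaves the acid-labile carbinol and all benzyl ethers alone, and an electron-rich aryl group does not promote base-induced isomerisation of the propynol to an enone.

Step 8
Reactants: 14 (±)-3-[2,5-bis(benzyloxy)-4-methoxyphenyl]-1-[2,4,6-tris(benzyloxy)-3,5-dimethoxyphenyl]prop-2-yn-1-ol
Product: 15 3-[2,5-bis(benzyloxy)-4-methoxyphenyl]-1-[2,4,6-tris(benzyloxy)-3,5-dimethoxyphenyl]prop-2-yn-1-one
Conditions: activated MnO2 (15 equiv), CH2Cl2, rt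
Reagents that add atoms: none
Why: MnO2 oxidation of an alcohol that is both benzylic and propargylic. The neutral heterogeneous oxidant avoids ionisation of the carbinol and leaves ethers and alkyne untouched.

Step 9
Reactants: 15 3-[2,5-bis(benzyloxy)-4-methoxyphenyl]-1-[2,4,6-tris(benzyloxy)-3,5-dimethoxyphenyl]prop-2-yn-1-one; 16 iodine monochloride
Product: 18 5,7-bis(benzyloxy)-2-[2,5-bis(benzyloxy)-4-methoxyphenyl]-3-iodo-6,8-dimethoxy-4H-chromen-4-one, via O-benzyl chromenone oxonium chloride 17 (not isolated)
Conditions: ICl (1.2 equiv, 1 M in CH2Cl2, added dropwise), CH2Cl2, −78 °C; aq. Na2S2O3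
Reagents that add atoms: iodine monochloride, ICl
Why: ICl adds to the alkyne of 15 as an iodonium-type electrophile, and one of the two equivalent ortho benzyloxy oxygens of ring A attacks the alkyne carbon bonded to ring B anti to iodine, which closes ring C in the 6-endo-dig mode and makes O1–C2 with iodine on C3. The resulting O-benzyl oxonium ion 17 is dealkylated by chloride at the benzylic carbon, a faster substitution than at the methyl group of the usual substrates, and benzyl chloride leaves. The closest known reaction type is the ICl-induced cyclisation of 2-methoxyaryl alkynyl ketones to 3-iodochromones; only the group removed from oxygen differs. No stereocentre is formed. Three selectivities are needed: oxygen attack at the ring-B-side carbon and not at the carbonyl-side carbon, closure by a ring-A oxygen and not by the 2'-benzyloxy oxygen of ring B, and activation of the alkyne ahead of iodination of an arene C–H. The first two are one question, because the 2'-oxygen can reach only the carbonyl-side carbon (5-endo-dig), where positive charge is opposed by the adjacent carbonyl, whereas the ring-B-side carbon is the conjugate position of the ynone and is stabilised by the 2'- and 4'-oxygens of ring B. Ring A has no C–H at all, and ring B is guarded by the low temperature, the near-stoichiometric charge of ICl and its electron-withdrawing ynone substituent. Because the two ortho oxygens of ring A are equivalent, only one chromone can form.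

Step 10
Reactants: 18 5,7-bis(benzyloxy)-2-[2,5-bis(benzyloxy)-4-methoxyphenyl]-3-iodo-6,8-dimethoxy-4H-chromen-4-one; 19 methanol
Product: 20 5,7-bis(benzyloxy)-2-[2,5-bis(benzyloxy)-4-methoxyphenyl]-3,6,8-trimethoxy-4H-chromen-4-one
Conditions: CuI (20 mol%), 1,10-phenanthroline (40 mol%), Cs2CO3 (2 equiv), MeOH–toluene, 100 °C, sealed
Reagents that add atoms: methanol, CO
Why: Ullmann-type C–O coupling of a C(sp2)–I bond with an alcohol under phenanthroline-ligated CuI. The carbonate base keeps the methoxide concentration low, which spares C2 of the chromone; every phenolic oxygen is a benzyl ether, so no phenoxide, and in particular not the 2'-oxygen, can compete for C3.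

Step 11
Reactants: 20 5,7-bis(benzyloxy)-2-[2,5-bis(benzyloxy)-4-methoxyphenyl]-3,6,8-trimethoxy-4H-chromen-4-one
Product: 21 5,7,2',5'-tetrahydroxy-3,6,8,4'-tetramethoxyflavone
Conditions: H2 (1 atm), 10% Pd/C, THF–MeOH, rt; filtration and concentration under argon
Reagents that add atoms: none
Why: Catalytic hydrogenolysis of four aryl benzyl ethers. The C2=C3 bond is tetrasubstituted and part of the chromone, so it should reduce far more slowly than the benzyl ethers cleave, and methyl ethers are inert; air is excluded in the work-up because ring B is a hydroquinone.

## Compound list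

1 | 2,4,6-trihydroxybenzaldehyde | O=Cc1c(O)cc(O)cc1O | starting material
2 | benzyl bromide | BrCc1ccccc1 | starting material
3 | 2,4,6-tris(benzyloxy)benzaldehyde | O=Cc1c(OCc2ccccc2)cc(OCc2ccccc2)cc1OCc1ccccc1 | intermediate
4 | N-bromosuccinimide | O=C1CCC(=O)N1Br | starting material
5 | 2,4,6-tris(benzyloxy)-3,5-dibromobenzaldehyde | O=Cc1c(OCc2ccccc2)c(Br)c(OCc2ccccc2)c(Br)c1OCc1ccccc1 | intermediate
6 | sodium methoxide | [Na+].[O-]C | starting material
7 | 2,4,6-tris(benzyloxy)-3,5-dimethoxybenzaldehyde | O=Cc1c(OCc2ccccc2)c(OC)c(OCc2ccccc2)c(OC)c1OCc1ccccc1 | intermediate
8 | ethynylmagnesium bromide | C#C[Mg]Br | starting material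
9 | (±)-1-[2,4,6-tris(benzyloxy)-3,5-dimethoxyphenyl]prop-2-yn-1-ol (racemic) | C#CC(O)c1c(OCc2ccccc2)c(OC)c(OCc2ccccc2)c(OC)c1OCc1ccccc1 | intermediate
10 | methoxyhydroquinone (2-methoxybenzene-1,4-diol) | COc1cc(O)ccc1O | starting material
11 | 1,4-bis(benzyloxy)-2-methoxybenzene | COc1cc(OCc2ccccc2)ccc1OCc1ccccc1 | intermediate
12 | N-iodosuccinimide | O=C1CCC(=O)N1I | starting material
13 | 1,4-bis(benzyloxy)-2-iodo-5-methoxybenzene | COc1cc(OCc2ccccc2)c(I)cc1OCc1ccccc1 | intermediate
14 | (±)-3-[2,5-bis(benzyloxy)-4-methoxyphenyl]-1-[2,4,6-tris(benzyloxy)-3,5-dimethoxyphenyl]prop-2-yn-1-ol (racemic) | COc1cc(OCc2ccccc2)c(C#CC(O)c2c(OCc3ccccc3)c(OC)c(OCc3ccccc3)c(OC)c2OCc2ccccc2)cc1OCc1ccccc1 | intermediate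
15 | 3-[2,5-bis(benzyloxy)-4-methoxyphenyl]-1-[2,4,6-tris(benzyloxy)-3,5-dimethoxyphenyl]prop-2-yn-1-one | COc1cc(OCc2ccccc2)c(C#CC(=O)c2c(OCc3ccccc3)c(OC)c(OCc3ccccc3)c(OC)c2OCc2ccccc2)cc1OCc1ccccc1 | intermediate
16 | iodine monochloride | ICl | starting material
17 | 1-benzyl-5,7-bis(benzyloxy)-2-[2,5-bis(benzyloxy)-4-methoxyphenyl]-3-iodo-6,8-dimethoxy-4-oxo-4H-chromen-1-ium chloride | COc1cc(OCc2ccccc2)c(C2=C(I)C(=O)c3c(OCc4ccccc4)c(OC)c(OCc4ccccc4)c(OC)c3[O+]2Cc2ccccc2)cc1OCc1ccccc1.[Cl-] | intermediate
18 | 5,7-bis(benzyloxy)-2-[2,5-bis(benzyloxy)-4-methoxyphenyl]-3-iodo-6,8-dimethoxy-4H-chromen-4-one | COc1cc(OCc2ccccc2)c(-c2oc3c(OC)c(OCc4ccccc4)c(OC)c(OCc4ccccc4)c3c(=O)c2I)cc1OCc1ccccc1 | intermediate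
19 | methanol | CO | starting material
20 | 5,7-bis(benzyloxy)-2-[2,5-bis(benzyloxy)-4-methoxyphenyl]-3,6,8-trimethoxy-4H-chromen-4-one | COc1cc(OCc2ccccc2)c(-c2oc3c(OC)c(OCc4ccccc4)c(OC)c(OCc4ccccc4)c3c(=O)c2OC)cc1OCc1ccccc1 | intermediate
21 | 5,7,2',5'-tetrahydroxy-3,6,8,4'-tetramethoxyflavone | COc1cc(O)c(-c2oc3c(OC)c(O)c(OC)c(O)c3c(=O)c2OC)cc1O | target

## Step count and least certain steps

Total step count: 11. Longest linear sequence: 9 steps (steps 1, 2, 3, 4, 7, 8, 9, 10, 11); the ring-B branch (steps 5 and 6) joins at step 7.

Step 9 (key step). The most likely failure is electrophilic iodination of ring B (its C3'–H lies between two alkoxy groups) in competition with activation of the alkyne, or closure by the 2'-benzyloxy oxygen onto the carbonyl-side alkyne carbon. Both arise because the ether-protected ring B is electron-rich. The fallback closes ring C without an electrophile and introduces iodine by metalation. It sets out from 15. MgBr2·OEt2 in toluene–ether should remove one of the two ortho benzyl groups through the carbonyl chelate and give 3-[2,5-bis(benzyloxy)-4-methoxyphenyl]-1-[2,4-bis(benzyloxy)-6-hydroxy-3,5-dimethoxyphenyl]prop-2-yn-1-one F1 as a hydrogen-bonded ortho-hydroxyaryl ynone. Diethylamine in ethanol should then close ring C of F1; the amine adds first to the alkyne carbon next to ring B, so the phenol can only form the six-membered ring, which gives 5,7-bis(benzyloxy)-2-[2,5-bis(benzyloxy)-4-methoxyphenyl]-6,8-dimethoxy-4H-chromen-4-one F2 with hydrogen on C3. Carbonyl-directed lithiation of F2 at C3 with LiN(iPr)2 in THF at −78 °C and an iodine quench comes back to the route at 18.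

Step 10. The most likely failure is reductive loss of iodine, or conjugate attack of methoxide at C2 with opening of ring C, since an α-iodoenone is a less usual partner for CuI-mediated etherification than an aryl iodide. The fallback makes the C3–O bond by oxidation of a carbon–metal bond and then methylates. It sets out from 18. Iodine–magnesium exchange with iPrMgCl·LiCl in THF at −40 °C, trapping with B(OMe)3 and oxidation in the same flask with NaBO3 should give 5,7-bis(benzyloxy)-2-[2,5-bis(benzyloxy)-4-methoxyphenyl]-3-hydroxy-6,8-dimethoxy-4H-chromen-4-one F3 as a flavonol. The only free hydroxyl of F3 is methylated with MeI and K2CO3 in acetone, which comes back at 20.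

Step 1. The most likely failure is benzylation at ring carbons C3 and C5 by the ambident phloroglucinol-type phenoxide, or incomplete alkylation of the hydrogen-bonded ortho hydroxyls. The fallback builds 3 by formylation instead of alkylating the aldehyde. It sets out from 2. Commercial 1,3,5-triacetoxybenzene F4 is treated with NaH and 2 in DMF containing a little water, so that each phenoxide is benzylated as it is released, which should give 1,3,5-tris(benzyloxy)benzene F5 with little C-benzylation. Vilsmeier–Haack formylation (POCl3, DMF) of F5 comes back at 3.

Step 3. The most likely failure is hydrodebromination at the two crowded positions, or attack of methoxide at the aldehyde or at a benzyloxy-bearing carbon activated by it. The fallback moves bromination and methoxylation ahead of the formyl group and also bypasses steps 1 and 2. It sets out from 2, by way of 1,3,5-triacetoxybenzene F4 and 1,3,5-tris(benzyloxy)benzene F5 as described for step 1. F5 is brominated with two equivalents of NBS (stoichiometry now matters, since three positions are free) to 1,3,5-tris(benzyloxy)-2,4-dibromobenzene F6 as the intended dibromide. Methoxylation of F6 with NaOMe and CuI should give 1,3,5-tris(benzyloxy)-2,4-dimethoxybenzene F7 as a pentaalkoxybenzene, and formylation of F7 at its last free position (POCl3, DMF) comes back at 7.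

Step 7. The most likely failure is ionisation or base-induced isomerisation of carbinol 9, oxidative homocoupling of its alkyne, or slow oxidative addition of the electron-rich, ortho-substituted iodide. The fallback reverses the roles and makes the carbinol by carbonyl addition. It sets out from 13. Sonogashira coupling with trimethylsilylacetylene (PdCl2(PPh3)2, CuI, Et3N) should give {[2,5-bis(benzyloxy)-4-methoxyphenyl]ethynyl}trimethylsilane F8 as the silyl-capped arylalkyne. K2CO3 in methanol removes the silyl group of F8 to give 1,4-bis(benzyloxy)-2-ethynyl-5-methoxybenzene F9 as the terminal alkyne. The lithium acetylide of F9 (n-BuLi, THF, −78 °C) is added to aldehyde 7, which comes back at 14.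

## Further compounds

F1 | step 9 | 3-[2,5-bis(benzyloxy)-4-methoxyphenyl]-1-[2,4-bis(benzyloxy)-6-hydroxy-3,5-dimethoxyphenyl]prop-2-yn-1-one | COc1cc(OCc2ccccc2)c(C#CC(=O)c2c(O)c(OC)c(OCc3ccccc3)c(OC)c2OCc2ccccc2)cc1OCc1ccccc1
F2 | step 9 | 5,7-bis(benzyloxy)-2-[2,5-bis(benzyloxy)-4-methoxyphenyl]-6,8-dimethoxy-4H-chromen-4-one | COc1cc(OCc2ccccc2)c(-c2cc(=O)c3c(OCc4ccccc4)c(OC)c(OCc4ccccc4)c(OC)c3o2)cc1OCc1ccccc1
F3 | step 10 | 5,7-bis(benzyloxy)-2-[2,5-bis(benzyloxy)-4-methoxyphenyl]-3-hydroxy-6,8-dimethoxy-4H-chromen-4-one | COc1cc(OCc2ccccc2)c(-c2oc3c(OC)c(OCc4ccccc4)c(OC)c(OCc4ccccc4)c3c(=O)c2O)cc1OCc1ccccc1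
F4 | step 1 | 1,3,5-triacetoxybenzene | CC(=O)Oc1cc(OC(C)=O)cc(OC(C)=O)c1
F5 | step 1 | 1,3,5-tris(benzyloxy)benzene | c1ccc(COc2cc(OCc3ccccc3)cc(OCc3ccccc3)c2)cc1
F6 | step 3 | 1,3,5-tris(benzyloxy)-2,4-dibromobenzene | Brc1c(OCc2ccccc2)cc(OCc2ccccc2)c(Br)c1OCc1ccccc1
F7 | step 3 | 1,3,5-tris(benzyloxy)-2,4-dimethoxybenzene | COc1c(OCc2ccccc2)cc(OCc2ccccc2)c(OC)c1OCc1ccccc1
F8 | step 7 | {[2,5-bis(benzyloxy)-4-methoxyphenyl]ethynyl}trimethylsilane | COc1cc(OCc2ccccc2)c(C#C[Si](C)(C)C)cc1OCc1ccccc1
F9 | step 7 | 1,4-bis(benzyloxy)-2-ethynyl-5-methoxybenzene | COc1cc(OCc2ccccc2)c(C#C)cc1OCc1ccccc1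
A1 | alternative 1 | 2-[3-(4-acetoxy-3,5-dimethoxyphenyl)-2-methoxy-3-oxopropanoyl]-5-methoxy-1,4-phenylene diacetate | COc1cc(OC(C)=O)c(C(=O)C(OC)C(=O)c2cc(OC)c(OC(C)=O)c(OC)c2)cc1OC(C)=O
A2 | alternative 1 | 7-acetoxy-2-(2,5-diacetoxy-4-methoxyphenyl)-3,6,8-trimethoxy-4H-chromen-4-one | COc1cc(OC(C)=O)c(-c2oc3c(OC)c(OC(C)=O)c(OC)cc3c(=O)c2OC)cc1OC(C)=O
A3 | alternative 2 | kojic acid (5-hydroxy-2-(hydroxymethyl)-4H-pyran-4-one) | OCc1cc(=O)c(O)co1
A4 | alternative 2 | 2-[2,5-bis(benzyloxy)-4-methoxyphenyl]-3-methoxy-6-(methoxymethyl)-4H-pyran-4-one | COCc1cc(=O)c(OC)c(-c2cc(OCc3ccccc3)c(OC)cc2OCc2ccccc2)o1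
A5 | alternative 2 | dimethyl methoxymalonate | COC(C(=O)OC)C(=O)OC
A6 | alternative 2 | 2-[2,5-bis(benzyloxy)-4-methoxyphenyl]-5,7-dihydroxy-3,6,8-trimethoxy-4H-chromen-4-one | COc1cc(OCc2ccccc2)c(-c2oc3c(OC)c(O)c(OC)c(O)c3c(=O)c2OC)cc1OCc1ccccc1
A7 | alternative 3 | 5,7-bis(benzyloxy)-6,8-dimethoxy-2,2-dimethyl-4H-1,3-benzodioxin-4-one | COc1c(OCc2ccccc2)c(OC)c2OC(C)(C)OC(=O)c2c1OCc1ccccc1
A8 | alternative 3 | 1-[2,5-bis(benzyloxy)-4-methoxyphenyl]-2-methoxyethan-1-one | COCC(=O)c1cc(OCc2ccccc2)c(OC)cc1OCc1ccccc1
A9 | alternative 3 | 5,7-bis(benzyloxy)-2-[2,5-bis(benzyloxy)-4-methoxyphenyl]-3,6,8-trimethoxy-4H-chromen-4-one (identical with 20) | COc1cc(OCc2ccccc2)c(-c2oc3c(OC)c(OCc4ccccc4)c(OC)c(OCc4ccccc4)c3c(=O)c2OC)cc1OCc1ccccc1
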